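## The problem

Compound 22 is a diarylheptanoid in which C1 to C5 of the heptane chain and one oxygen form an oxane: C1 bears ring A (3,4-dihydroxy-5-methoxyphenyl), C3 a free hydroxyl, and C5 the C6–C7 ethylene that ends in ring B (4-hydroxy-3-methoxyphenyl). The stereocentres C1 (S), C3 (R) and C5 (S) put all three substituents on one face of the ring, equatorial in the chair. Read along the open chain, this makes the oxygens on C1 and C3 1,3-anti, so an acyclic precursor must be an anti diol and not the more easily made syn one. C1 and C3 can each be set on an open chain by reagent-controlled addition to an aldehyde, whereas C5, the carbon next to the ring oxygen, can be carried as a hemiacetal and set last, on the ring, under the control of a centre already present. The material is sensitive: the ring A catechol and the ring B phenol oxidise easily and must stay masked to the end; the C1–O bond is a benzylic ether para to an oxygen substituent, so strong acid can ionise it and forcing hydrogenation can cleave it; β-oxygenated aldehydes on the way eliminate under base. The feature that opens the key step is that O3 and C6 lie on the same face of the ring, attached to C3 and C5 across C4. One silicon atom between O3 and C6 closes a six-membered ring, so an alkynylsilyl group on O3 can carry C6, C7 and ring B and can bond C6 to a radical at C5 only from the face of O3, which is also the face of ring A.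

## Retrosynthesis

22 from 21. No skeletal bond is cut. The C6–C7 ethylene is taken back to a styrene and the three phenols to benzyl ethers, because one hydrogenation then does both jobs and the catechol appears only in the last flask. Acid-labile or silyl phenol protection would add a step or expose the benzylic C1–O bond to acid. The forward reaction must saturate the alkene and cleave three aryl benzyl ethers without hydrogenolysis of the ring C1–O bond.

21 from 20. The C3 hydroxyl and the vinylic hydrogen on C6 are joined through a dimethylsilylene group, giving the bridged siloxane 20 (Si–O and Si–C6 put back). This added ring simplifies nothing by itself; it makes the C5–C6 bond intramolecular one step earlier. The forward step asks fluoride to cleave both the Si–O and the Si–C(sp2) bond.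

20 from 19 (key). The C5–C6 bond is cut homolytically, which opens the siloxane to the alkynylsilyl ether of phenyl selenoglycoside 19. The neighbouring cuts are weaker:
- An ionic C-glycosylation at C5 would deliver carbon axially, trans to ring A.
- Cutting C6–C7 leaves C5 unset and needs an sp3–sp3 coupling.
- Cutting C5–O requires the whole chain with C5 already resolved.

The radical cut removes C6, C7 and ring B in one piece and leaves a 2,4-dideoxy glycosyl selenide with two stereocentres. The forward reaction must form the bond on the face of O3, although a free anomeric radical would react axially.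

19 from 13, 15 and 16. The O–Si and Si–C(sp) bonds are cut. Dichlorodimethylsilane 16 is the linchpin: an acetylide replaces one chloride and the C3 hydroxyl of 13 the other. Alkyne 15 comes from aldehyde 14 by one-carbon homologation, so ring B, C7 and C6 derive from the benzyl ether of vanillin. The forward silylation must leave the selenide alone, and its product is a labile silyl ether.

13 from 12 from 9. The C5–Se bond is cut to lactol 12 (hemiacetal exchange). Lactol 12 is the closed form of hydroxy aldehyde 11, whose aldehyde carbon is the inner alkene carbon of diol 9. A selenide is preferred to a halide or thioether: it survives silylation and chromatography and is abstracted rapidly by tin radicals. The lactol can only close in the six-membered sense, so C3 needs no protecting group. The forward steps require alkene cleavage beside an electron-rich arene and anomeric substitution without ionising C1–O.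

9 from 8 from 7 and 3. The C3–C4 bond is cut: allylboronate 3 adds to β-silyloxy aldehyde 7. An aldol construction would bring these carbons at a higher oxidation level and need a later reduction; allylation gives the carbinol directly and the alkene is a masked C5 aldehyde. The forward reaction must give the 1,3-anti isomer, which on a β-silyloxy aldehyde has to come from the catalyst.

7 from 5 from 4 from 2 and 3; 2 from 1. The C1–C2 bond is cut in the same way: allylation of ring A aldehyde 2, silylation to 5 and alkene cleavage. The same reagent 3 and reaction type serve twice, with the two enantiomers of one catalyst. Aldehyde 2 is the dibenzyl ether of 5-hydroxyvanillin 1. The first allylation must set C1 (S) with high enantioselectivity, since every later centre is built relative to it.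

## Roads not taken

Alternative 1: Aldolase lactol as the C1–C6 core.
- Cut: the C1–aryl bond and the C6–C7 bond.
- Key step: an aldolase adds two molecules of acetaldehyde A3 in sequence to chloroacetaldehyde A2, forming C4–C5 and then C2–C3, and the product closes to lactol A1.
- Merits: two carbinol centres from the commodity aldehydes A2 and A3, in water, with no protecting group, in one step of proven scalability.
- Weak points for 22:
  - The enzyme gives the 1,3-syn relation (hydroxyl trans to the chloromethyl group on the ring), whereas 22 needs anti. C3 of A1 has the spatial arrangement of 22 but C5 has the opposite one. C5 is the ring C–O carbon, so it could only be corrected by opening the lactol and closing the final ring by displacement at C5 with inversion by the C1 oxygen.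
  - Neither aryl ring is present. Ring A must be added at C1, creating a new stereocentre without obvious control. Ring B must enter by substitution of a β-oxygenated primary chloride with a benzylic nucleophile.
- Comparison: A1 is reached in one step, where the chosen route needs seven to reach lactol 12; in cost and catalysis this road is better. Against it, 12 already carries ring A, the correct C1 and the anti relation. The two carbon–carbon bond formations, the inversion at C5 and the control of C1 that follow A1 would consume more than the steps saved.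

Alternative 2: Oxidative benzylic C–H cyclisation.
- Cut: C1–C2, with ring closure.
- Key step: in the acyclic ether A5 (ring A benzyl ether of the C5 carbinol, enol acetate at C3, ring B as pivalate), 2,3-dichloro-5,6-dicyano-1,4-benzoquinone oxidises the benzylic CH2 of ring A to an oxocarbenium ion. The enol acetate attacks it and gives oxan-4-one A4.
- Merits: ring and C1–C2 form together; C1 is set from C5 through a chair transition state with both substituents equatorial; only C5 needs asymmetric synthesis; ring A enters as a simple benzylic alcohol; C3 follows by hydride reduction to the equatorial alcohol.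
- Weak points for 22:
  - The oxidant meets electron-rich arenes, and the benzyl groups on ring A are themselves benzylic ethers.
  - Ring B must be deactivated as an ester, so two deprotection modes are needed.
  - A4 still holds an oxidisable benzylic C1–H next to the most electron-rich ring.
  - C3 is set late, by substrate control.
- Comparison: in step count, and in setting the ring and a stereocentre at once, this road is at least equal and probably shorter. The chosen plan sets against it:
  - no oxidation near the electron-rich rings;
  - one protecting group for all phenols and a single final hydrogenation;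
  - C3 in place at the right oxidation level before the ring chemistry;
  - a C5 configuration enforced by a covalent bridge, not by a conformational preference.

Alternative 3: Dithiane linchpin between two epoxides.
- Cut: C2–C3 and C3–C4 together.
- Key step: lithiated silyl dithiane A7 opens ring A oxirane A8 at CH2; hexamethylphosphoramide triggers a 1,4-Brook rearrangement; the relayed anion opens ring B oxirane A9. The product A6 carries C1 as silyl ether, C5 as free alcohol and C3 as dithiane.
- Merits: the most convergent assembly, three components in one flask; both carbinols from epoxides available by hydrolytic kinetic resolution; the two oxygens are differentiated.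
- Weak points for 22:
  - No ring is closed.
  - A8 is a styrene-type oxide with a para oxygen, so benzylic opening and rearrangement compete with attack at CH2.
  - The C5 carbinol of A6 has the configuration opposite to the ring carbon of 22. The oxane must therefore be closed by displacement of an activated C5 oxygen by the C1 alkoxide, next to a quaternary dithiane carbon whose sulfur can participate.
  - Dithiane removal needs oxidants or soft metal salts beside electron-rich arenes, and C3 still requires a ketone reduction.
- Comparison: this road wins on convergence, and the chosen plan has the longer linear sequence (twelve steps, with tin and selenium). After its key step the chosen plan needs two steps, whereas A6 needs about five, one of them a difficult closure. In the chosen plan all three stereocentres are settled by the time ring B is attached.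

Key step: step 11

Assumption: chain numbering is used throughout (C1 bears ring A, C3 the hydroxyl, C5 the side chain, C6–C7 lead to ring B).
Assumption: TRIP is 3,3'-bis(2,4,6-triisopropylphenyl)-1,1'-binaphthyl-2,2'-diyl hydrogen phosphate; its (R) enantiomer is taken to direct the allyl group of 3 to the Re face of an aldehyde and its (S) enantiomer to the Si face. If the sense is opposite for either aldehyde, the other catalyst enantiomer is used in that step.
Assumption: 4-(benzyloxy)-3-methoxybenzaldehyde 14, the benzyl ether of vanillin, is bought. If made in-house from vanillin under the conditions of step 1, one step is added.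

## Route

Step 1
Reactants: 1 3,4-dihydroxy-5-methoxybenzaldehyde (5-hydroxyvanillin)
Product: 2 3,4-bis(benzyloxy)-5-methoxybenzaldehyde
Conditions: BnBr (2.4 equiv), K2CO3, DMF, 60 °C
Reagents that add atoms: benzyl bromide, BrCc1ccccc1
Why: Williamson ether synthesis; both phenols are alkylated under carbonate base and the aldehyde is untouched, so the catechol is masked in a form that resists every later step and falls in the final hydrogenation.

Step 2
Reactants: 2 3,4-bis(benzyloxy)-5-methoxybenzaldehyde; 3 allylboronic acid pinacol ester
Product: 4 (1S)-1-[3,4-bis(benzyloxy)-5-methoxyphenyl]but-3-en-1-ol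
Conditions: (S)-TRIP (5 mol %), PhMe, −30 °C; aq. NaHCO3 work-up
Reagents that add atoms: none
Why: Chiral phosphoric acid-catalysed allylboration through a closed chair transition state in which the acid binds the boronate oxygen and the formyl hydrogen; the (S) catalyst is expected to expose the Si face of the aryl aldehyde, which gives the (S) carbinol at C1, and an aryl aldehyde without ortho substituents is the most favourable substrate class.

Step 3
Reactants: 4 (1S)-1-[3,4-bis(benzyloxy)-5-methoxyphenyl]but-3-en-1-ol
Product: 5 {[(1S)-1-[3,4-bis(benzyloxy)-5-methoxyphenyl]but-3-en-1-yl]oxy}(tert-butyl)dimethylsilane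
Conditions: TBSCl, imidazole, DMF, rt
Reagents that add atoms: tert-butyldimethylsilyl chloride, CC(C)(C)[Si](C)(C)Cl
Why: Silyl ether formation under imidazole catalysis; the protected benzylic oxygen cannot form hemiacetals or assist elimination once C3 becomes an aldehyde, and the silyl ether survives steps 4 and 5 yet is removed by fluoride without touching benzyl ethers.

Step 4
Reactants: 5 {[(1S)-1-[3,4-bis(benzyloxy)-5-methoxyphenyl]but-3-en-1-yl]oxy}(tert-butyl)dimethylsilane
Product: 7 (3S)-3-[3,4-bis(benzyloxy)-5-methoxyphenyl]-3-[(tert-butyldimethylsilyl)oxy]propanal, via vicinal diol 6 (not isolated)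
Conditions: K2OsO4·2H2O (2 mol %), NaIO4, 2,6-lutidine, dioxane/H2O, rt
Reagents that add atoms: sodium periodate, [Na+].[O-]I(=O)(=O)=O; water, O
Why: Lemieux–Johnson cleavage (catalytic dihydroxylation of the terminal alkene, then periodate cleavage of diol 6); it is preferred to ozone because the trialkoxyarene is not attacked, 2,6-lutidine suppresses over-oxidation, and 7 is used at once because base would eliminate the β-silyloxy group.

Step 5
Reactants: 7 (3S)-3-[3,4-bis(benzyloxy)-5-methoxyphenyl]-3-[(tert-butyldimethylsilyl)oxy]propanal; 3 allylboronic acid pinacol ester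
Product: 8 (4R,6S)-6-[3,4-bis(benzyloxy)-5-methoxyphenyl]-6-[(tert-butyldimethylsilyl)oxy]hex-1-en-4-ol
Conditions: (R)-TRIP (10 mol %), PhMe, −30 °C; aq. NaHCO3 work-up
Reagents that add atoms: none
Why: The same phosphoric acid-catalysed allylboration, now under catalyst control on an aliphatic aldehyde; the (R) catalyst is expected to send the allyl group to the Re face, which gives the (R) carbinol at C3, 1,3-anti to the C1 oxygen, and the minor enantiomer of 7 is carried into a syn diastereomer that chromatography removes.

Step 6
Reactants: 8 (4R,6S)-6-[3,4-bis(benzyloxy)-5-methoxyphenyl]-6-[(tert-butyldimethylsilyl)oxy]hex-1-en-4-ol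
Product: 9 (1S,3R)-1-[3,4-bis(benzyloxy)-5-methoxyphenyl]hex-5-ene-1,3-diol
Conditions: Bu4NF, THF, 0 °C to rt
Reagents that add atoms: none
Why: Fluoride-mediated desilylation driven by the Si–F bond; benzyl ethers, the alkene and both carbinol centres are unaffected, and the C1 hydroxyl needed to close the lactol is set free.

Step 7
Reactants: 9 (1S,3R)-1-[3,4-bis(benzyloxy)-5-methoxyphenyl]hex-5-ene-1,3-diol
Product: 12 (4S,6S)-6-[3,4-bis(benzyloxy)-5-methoxyphenyl]oxane-2,4-diol as anomeric mixture, via tetraol 10 (not isolated), via hydroxy aldehyde 11 (not isolated)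
Conditions: K2OsO4·2H2O (2 mol %), NaIO4, 2,6-lutidine, dioxane/H2O, rt
Reagents that add atoms: sodium periodate, [Na+].[O-]I(=O)(=O)=O; water, O
Why: Lemieux–Johnson cleavage; only the vicinal diol of 10 is cleaved (the 1,3-diol is inert to periodate), and aldehyde 11 is trapped at once by the C1 hydroxyl as the six-membered lactol, since the C3 hydroxyl could only close a four-membered ring; C1 and C3 are not touched.

Step 8
Reactants: 12 (4S,6S)-6-[3,4-bis(benzyloxy)-5-methoxyphenyl]oxane-2,4-diol
Product: 13 (2S,4S)-2-[3,4-bis(benzyloxy)-5-methoxyphenyl]-6-(phenylselanyl)oxan-4-ol as anomeric mixture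
Conditions: PhSeH (1.5 equiv), BF3·OEt2 (0.3 equiv), 4 Å MS, CH2Cl2, −78 to −40 °C
Reagents that add atoms: benzeneselenol, [SeH]c1ccccc1
Why: Lewis acid-promoted selenoglycosidation; the hemiacetal ionises to the ring oxocarbenium ion far more readily than the secondary C3 alcohol or the benzylic C1–O bond, the soft selenol captures it, and both anomers are kept because they give the same C5 radical.

Step 9
Reactants: 14 4-(benzyloxy)-3-methoxybenzaldehyde
Product: 15 1-(benzyloxy)-4-ethynyl-2-methoxybenzene
Conditions: dimethyl (1-diazo-2-oxopropyl)phosphonate, K2CO3, MeOH, rt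
Reagents that add atoms: dimethyl (1-diazo-2-oxopropyl)phosphonate, COP(=O)(OC)C(=[N+]=[N-])C(C)=O
Why: Ohira–Bestmann variant of the Seyferth–Gilbert homologation; methanolysis of the acetyl group frees the diazophosphonate anion, which olefinates the aryl aldehyde, and loss of N2 with 1,2-hydrogen shift gives the terminal alkyne whose two carbons become C7 and C6.

Step 10
Reactants: 13 (2S,4S)-2-[3,4-bis(benzyloxy)-5-methoxyphenyl]-6-(phenylselanyl)oxan-4-ol; 15 1-(benzyloxy)-4-ethynyl-2-methoxybenzene; 16 dichlorodimethylsilane
Product: 19 (2S,4S)-2-[3,4-bis(benzyloxy)-5-methoxyphenyl]-4-[({[4-(benzyloxy)-3-methoxyphenyl]ethynyl}dimethylsilyl)oxy]-6-(phenylselanyl)oxane as anomeric mixture, via lithium acetylide 17 (not isolated), via alkynylchlorosilane 18 (not isolated)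
Conditions: 15, n-BuLi, THF, −78 °C; add to 16 (5 equiv), −78 °C to rt; evaporate excess 16; then 13, imidazole, CH2Cl2, 0 °C to rt
Reagents that add atoms: none
Why: Acetylide 17 displaces one chloride of 16, which is used in excess so that the second chloride remains and the surplus is removed by evaporation; the Si–Cl bond of 18 then silylates the unhindered equatorial C3 hydroxyl of 13 (silyl ether formation), the selenide never meets butyllithium because 13 is added last, and the moisture-sensitive ether is passed only through a short pad of deactivated silica.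

Step 11
Reactants: 19 (2S,4S)-2-[3,4-bis(benzyloxy)-5-methoxyphenyl]-4-[({[4-(benzyloxy)-3-methoxyphenyl]ethynyl}dimethylsilyl)oxy]-6-(phenylselanyl)oxane
Product: 20 (1S,5R,7S)-4-{[4-(benzyloxy)-3-methoxyphenyl]methylidene}-7-[3,4-bis(benzyloxy)-5-methoxyphenyl]-3,3-dimethyl-2,6-dioxa-3-silabicyclo[3.3.1]nonane as mixture of alkene isomers
Conditions: Bu3SnH (1.5 equiv, syringe pump), AIBN (0.2 equiv), PhH (0.01 M), 80 °C
Reagents that add atoms: none
Why: The tributyltin radical abstracts the phenylselanyl group from either anomer of 19 and gives one α-alkoxy radical at C5, which adds to the silicon-bound alkyne carbon C6; the aryl-stabilised vinyl radical at C7 then takes hydrogen from Bu3SnH and carries the chain. The closest known reaction type is the temporary silicon connection radical C-glycosylation, in which an alkynylsilyl ether on a ring hydroxyl of a selenoglycoside traps the anomeric radical. The one ring closed is the six-membered siloxane C5–C6–Si–O–C3–C4, formed 6-exo-dig, which with the oxane makes the bridged bicyclo[3.3.1] skeleton. The new stereocentre C5 is controlled by the tether: C6 is held by O3 and can reach C5 only on the face of O3, so the new bond is cis to O3 and, because C1 and C3 are already cis, cis to ring A. Cyclisation must outrun reduction of the C5 radical by the stannane, which slow addition of Bu3SnH at high dilution secures. Exo attack must beat endo attack, which the six-membered ring size and the benzylic stabilisation of the resulting vinyl radical both favour. The oxane has to leave its all-equatorial chair for a boat in which C3 and C5 are bridged through O3, silicon and C6 and ring A sits in the unhindered bowsprit position at C1; this is the price of overriding the axial preference of an anomeric radical. The alkene geometry is not controlled and need not be, since C6=C7 is hydrogenated in step 13.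

Step 12
Reactants: 20 (1S,5R,7S)-4-{[4-(benzyloxy)-3-methoxyphenyl]methylidene}-7-[3,4-bis(benzyloxy)-5-methoxyphenyl]-3,3-dimethyl-2,6-dioxa-3-silabicyclo[3.3.1]nonane
Product: 21 (2R,4R,6S)-2-{2-[4-(benzyloxy)-3-methoxyphenyl]ethenyl}-6-[3,4-bis(benzyloxy)-5-methoxyphenyl]oxan-4-ol as mixture of alkene isomers
Conditions: Bu4NF (3 equiv), DMF, 60 °C
Reagents that add atoms: none
Why: Fluoride attacks the alkoxy-substituted silicon, opens the Si–O bond and, through a pentacoordinate fluorosilicate, protodesilylates the vinyl carbon (fluoride-induced protodesilylation of a cyclic vinyl siloxane); the C3 hydroxyl and the styrene are released, the oxane relaxes to the all-equatorial chair, and no stereocentre is involved.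

Step 13
Reactants: 21 (2R,4R,6S)-2-{2-[4-(benzyloxy)-3-methoxyphenyl]ethenyl}-6-[3,4-bis(benzyloxy)-5-methoxyphenyl]oxan-4-ol
Product: 22 (2S,4R,6S)-2-(3,4-dihydroxy-5-methoxyphenyl)-6-[2-(4-hydroxy-3-methoxyphenyl)ethyl]oxan-4-ol
Conditions: H2 (1 atm), 10% Pd/C, EtOAc/MeOH, rt
Reagents that add atoms: none
Why: Catalytic hydrogenation saturates the styrene and hydrogenolyses the three aryl benzyl ethers in one operation; under neutral conditions aryl benzyl ethers are cleaved much faster than the ring benzylic C1–O bond, so the oxane should survive if the reaction is stopped at full debenzylation.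

## Compound list

1 | 3,4-dihydroxy-5-methoxybenzaldehyde (5-hydroxyvanillin) | COc1cc(C=O)cc(O)c1O | starting material
2 | 3,4-bis(benzyloxy)-5-methoxybenzaldehyde | COc1cc(C=O)cc(OCc2ccccc2)c1OCc1ccccc1 | intermediate
3 | allylboronic acid pinacol ester | C=CCB1OC(C)(C)C(C)(C)O1 | starting material
4 | (1S)-1-[3,4-bis(benzyloxy)-5-methoxyphenyl]but-3-en-1-ol | C=CC[C@@H](c1cc(OCc2ccccc2)c(OCc2ccccc2)c(OC)c1)O | intermediate
5 | {[(1S)-1-[3,4-bis(benzyloxy)-5-methoxyphenyl]but-3-en-1-yl]oxy}(tert-butyl)dimethylsilane | C=CC[C@@H](c1cc(OCc2ccccc2)c(OCc2ccccc2)c(OC)c1)O[Si](C)(C)C(C)(C)C | intermediate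
6 | (4S)-4-[3,4-bis(benzyloxy)-5-methoxyphenyl]-4-[(tert-butyldimethylsilyl)oxy]butane-1,2-diol, both C2 epimers, not isolated | OCC(O)C[C@@H](c1cc(OCc2ccccc2)c(OCc2ccccc2)c(OC)c1)O[Si](C)(C)C(C)(C)C | intermediate
7 | (3S)-3-[3,4-bis(benzyloxy)-5-methoxyphenyl]-3-[(tert-butyldimethylsilyl)oxy]propanal | O=CC[C@@H](c1cc(OCc2ccccc2)c(OCc2ccccc2)c(OC)c1)O[Si](C)(C)C(C)(C)C | intermediate
8 | (4R,6S)-6-[3,4-bis(benzyloxy)-5-methoxyphenyl]-6-[(tert-butyldimethylsilyl)oxy]hex-1-en-4-ol (chain C1 S, C3 R, 1,3-anti) | C=CC[C@@H](O)C[C@@H](c1cc(OCc2ccccc2)c(OCc2ccccc2)c(OC)c1)O[Si](C)(C)C(C)(C)C | intermediate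
9 | (1S,3R)-1-[3,4-bis(benzyloxy)-5-methoxyphenyl]hex-5-ene-1,3-diol | C=CC[C@@H](O)C[C@@H](c1cc(OCc2ccccc2)c(OCc2ccccc2)c(OC)c1)O | intermediate
10 | (1S,3S)-1-[3,4-bis(benzyloxy)-5-methoxyphenyl]hexane-1,3,5,6-tetrol, both C5 epimers, C1 and C3 unchanged in space, not isolated | OCC(O)C[C@@H](O)C[C@@H](c1cc(OCc2ccccc2)c(OCc2ccccc2)c(OC)c1)O | intermediate
11 | (3S,5S)-5-[3,4-bis(benzyloxy)-5-methoxyphenyl]-3,5-dihydroxypentanal, not isolated | O=CC[C@@H](O)C[C@@H](c1cc(OCc2ccccc2)c(OCc2ccccc2)c(OC)c1)O | intermediate
12 | (4S,6S)-6-[3,4-bis(benzyloxy)-5-methoxyphenyl]oxane-2,4-diol, anomeric mixture | OC1C[C@@H](O)C[C@@H](c2cc(OCc3ccccc3)c(OCc3ccccc3)c(OC)c2)O1 | intermediate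
13 | (2S,4S)-2-[3,4-bis(benzyloxy)-5-methoxyphenyl]-6-(phenylselanyl)oxan-4-ol, anomeric mixture | c1ccccc1[Se]C2C[C@@H](O)C[C@@H](c3cc(OCc4ccccc4)c(OCc4ccccc4)c(OC)c3)O2 | intermediate
14 | 4-(benzyloxy)-3-methoxybenzaldehyde | COc1cc(C=O)ccc1OCc1ccccc1 | starting material
15 | 1-(benzyloxy)-4-ethynyl-2-methoxybenzene | C#Cc1ccc(OCc2ccccc2)c(OC)c1 | intermediate
16 | dichlorodimethylsilane | C[Si](C)(Cl)Cl | starting material
17 | lithium [4-(benzyloxy)-3-methoxyphenyl]acetylide, not isolated | [Li]C#Cc1ccc(OCc2ccccc2)c(OC)c1 | intermediate
18 | {[4-(benzyloxy)-3-methoxyphenyl]ethynyl}(chloro)dimethylsilane, not isolated | C[Si](C)(Cl)C#Cc1ccc(OCc2ccccc2)c(OC)c1 | intermediate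
19 | (2S,4S)-2-[3,4-bis(benzyloxy)-5-methoxyphenyl]-4-[({[4-(benzyloxy)-3-methoxyphenyl]ethynyl}dimethylsilyl)oxy]-6-(phenylselanyl)oxane, anomeric mixture | c1ccccc1[Se]C2C[C@@H](O[Si](C)(C)C#Cc3ccc(OCc4ccccc4)c(OC)c3)C[C@@H](c3cc(OCc4ccccc4)c(OCc4ccccc4)c(OC)c3)O2 | intermediate
20 | (1S,5R,7S)-4-{[4-(benzyloxy)-3-methoxyphenyl]methylidene}-7-[3,4-bis(benzyloxy)-5-methoxyphenyl]-3,3-dimethyl-2,6-dioxa-3-silabicyclo[3.3.1]nonane, alkene isomers | COc1cc(C=C3[C@H]2C[C@@H](O[Si]3(C)C)C[C@@H](c4cc(OCc5ccccc5)c(OCc5ccccc5)c(OC)c4)O2)ccc1OCc1ccccc1 | intermediate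
21 | (2R,4R,6S)-2-{2-[4-(benzyloxy)-3-methoxyphenyl]ethenyl}-6-[3,4-bis(benzyloxy)-5-methoxyphenyl]oxan-4-ol, alkene isomers | COc1cc(C=C[C@H]2C[C@@H](O)C[C@@H](c3cc(OCc4ccccc4)c(OCc4ccccc4)c(OC)c3)O2)ccc1OCc1ccccc1 | intermediate
22 | (2S,4R,6S)-2-(3,4-dihydroxy-5-methoxyphenyl)-6-[2-(4-hydroxy-3-methoxyphenyl)ethyl]oxan-4-ol | COc1cc(CC[C@H]2C[C@@H](O)C[C@@H](c3cc(O)c(O)c(OC)c3)O2)ccc1O | target

## Step count and least certain steps

Total step count: 13. Longest linear sequence: 12 steps (steps 1 to 8 and 10 to 13, from 1); step 9 is a one-step branch from 14.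

Step 11 (key step). The most likely failure is reduction of the C5 radical by the stannane before it cyclises, because the boat-like transition state is slow. A second is hydrogen transfer from the benzylic, oxygen-bearing C1–H to the vinyl radical through a six-membered transition state, which would erode the configuration at C1. The fallback leaves the route at lactol 12 and returns at 22; it forms C5–C6 ionically and sets C5 by hydride. Ag2CO3 on Celite, which oxidises lactols in preference to secondary alcohols, should give the hydroxy lactone F1, and TBSCl with imidazole then gives the lactone silyl ether F2. Lithium acetylide 17 at −78 °C adds to the lactone carbonyl and gives the alkynyl hemiketal F3. Et3SiH with BF3·OEt2 at −78 °C reduces the derived alkynyl oxocarbenium ion by axial hydride delivery, which leaves the alkynyl group equatorial, cis to ring A and O3, and gives the alkynyl oxane silyl ether F4. Bu4NF gives the alkynyl oxanol F5, and hydrogenation over Pd/C reduces the alkyne and removes the benzyl ethers to give 22.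

Step 5. The risk is poor diastereocontrol: the catalyst may not fully dominate the existing β-silyloxy centre on an aliphatic aldehyde, and the anti and syn alcohols may be hard to separate. The fallback leaves at aldehyde 7 and returns at diol 9; it moves stereocontrol from the catalyst to the C1 centre. CH2=CHCH2MgBr at −78 °C gives the C3-epimeric alcohols F6 without any need for control, and Dess–Martin periodinane buffered with NaHCO3 gives the β-silyloxy ketone F7. HF·pyridine gives the β-hydroxy ketone F8. Me4NBH(OAc)3 in MeCN/AcOH at −30 °C (Evans–Saksena reduction) then delivers hydride from boron bound to the C1 oxygen and gives the 1,3-anti diol 9.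

Step 8. The risk is ionisation of the benzylic C1–O bond by the Lewis acid over the time a free lactol needs, with epimerisation at C1 or ring opening by the selenol. The fallback leaves at lactol 12 and returns at 13. Ac2O, pyridine and DMAP give the diacetate F9. PhSeH with a catalytic amount of BF3·OEt2 at −78 °C exchanges only the anomeric acetate, a far better leaving group that reacts at lower temperature, and gives the acetylated selenoglycoside F10. K2CO3 in MeOH removes the C3 acetate and gives 13.

Step 13. The risk is over-reduction: hydrogenolysis of the allylic C5–O bond before the alkene is saturated, or of the benzylic C1–O bond once ring A is debenzylated. The fallback leaves at 21 and returns at 22. Diimide, generated from 2-nitrobenzenesulfonylhydrazide and Et3N, saturates the styrene without any C–O cleavage and gives the saturated tribenzyl ether F11. BCl3 with pentamethylbenzene as cation scavenger in CH2Cl2 at −78 °C then removes the three aryl benzyl ethers by a non-reductive path and gives 22.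

## Further compounds

F1 | step 11 | 6-[3,4-bis(benzyloxy)-5-methoxyphenyl]-4-hydroxyoxan-2-one, C1 and C3 as in 12 | O=C1C[C@@H](O)C[C@@H](c2cc(OCc3ccccc3)c(OCc3ccccc3)c(OC)c2)O1
F2 | step 11 | 6-[3,4-bis(benzyloxy)-5-methoxyphenyl]-4-[(tert-butyldimethylsilyl)oxy]oxan-2-one, C1 and C3 as in 12 | O=C1C[C@@H](O[Si](C)(C)C(C)(C)C)C[C@@H](c2cc(OCc3ccccc3)c(OCc3ccccc3)c(OC)c2)O1
F3 | step 11 | 2-{[4-(benzyloxy)-3-methoxyphenyl]ethynyl}-6-[3,4-bis(benzyloxy)-5-methoxyphenyl]-4-[(tert-butyldimethylsilyl)oxy]oxan-2-ol, anomeric mixture | OC1(C#Cc2ccc(OCc3ccccc3)c(OC)c2)C[C@@H](O[Si](C)(C)C(C)(C)C)C[C@@H](c2cc(OCc3ccccc3)c(OCc3ccccc3)c(OC)c2)O1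
F4 | step 11 | all-cis 2-{[4-(benzyloxy)-3-methoxyphenyl]ethynyl}-6-[3,4-bis(benzyloxy)-5-methoxyphenyl]-4-[(tert-butyldimethylsilyl)oxy]oxane, C1, C3 and C5 arranged as in 22 | COc1cc(C#C[C@H]2C[C@@H](O[Si](C)(C)C(C)(C)C)C[C@@H](c3cc(OCc4ccccc4)c(OCc4ccccc4)c(OC)c3)O2)ccc1OCc1ccccc1
F5 | step 11 | all-cis 2-{[4-(benzyloxy)-3-methoxyphenyl]ethynyl}-6-[3,4-bis(benzyloxy)-5-methoxyphenyl]oxan-4-ol, C1, C3 and C5 arranged as in 22 | COc1cc(C#C[C@H]2C[C@@H](O)C[C@@H](c3cc(OCc4ccccc4)c(OCc4ccccc4)c(OC)c3)O2)ccc1OCc1ccccc1
F6 | step 5 | (6S)-6-[3,4-bis(benzyloxy)-5-methoxyphenyl]-6-[(tert-butyldimethylsilyl)oxy]hex-1-en-4-ol, both C4 epimers | C=CCC(O)C[C@@H](c1cc(OCc2ccccc2)c(OCc2ccccc2)c(OC)c1)O[Si](C)(C)C(C)(C)C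
F7 | step 5 | (6S)-6-[3,4-bis(benzyloxy)-5-methoxyphenyl]-6-[(tert-butyldimethylsilyl)oxy]hex-1-en-4-one | C=CCC(=O)C[C@@H](c1cc(OCc2ccccc2)c(OCc2ccccc2)c(OC)c1)O[Si](C)(C)C(C)(C)C
F8 | step 5 | (6S)-6-[3,4-bis(benzyloxy)-5-methoxyphenyl]-6-hydroxyhex-1-en-4-one | C=CCC(=O)C[C@@H](c1cc(OCc2ccccc2)c(OCc2ccccc2)c(OC)c1)O
F9 | step 8 | 6-[3,4-bis(benzyloxy)-5-methoxyphenyl]oxane-2,4-diyl diacetate, C1 and C3 as in 12, anomeric mixture | CC(=O)OC1C[C@@H](OC(C)=O)C[C@@H](c2cc(OCc3ccccc3)c(OCc3ccccc3)c(OC)c2)O1
F10 | step 8 | 2-[3,4-bis(benzyloxy)-5-methoxyphenyl]-6-(phenylselanyl)oxan-4-yl acetate, C1 and C3 as in 13, anomeric mixture | c1ccccc1[Se]C2C[C@@H](OC(C)=O)C[C@@H](c3cc(OCc4ccccc4)c(OCc4ccccc4)c(OC)c3)O2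
F11 | step 13 | 2-{2-[4-(benzyloxy)-3-methoxyphenyl]ethyl}-6-[3,4-bis(benzyloxy)-5-methoxyphenyl]oxan-4-ol, C1, C3 and C5 arranged as in 22 | COc1cc(CC[C@H]2C[C@@H](O)C[C@@H](c3cc(OCc4ccccc4)c(OCc4ccccc4)c(OC)c3)O2)ccc1OCc1ccccc1
A1 | alternative 1 | (4R,6S)-6-(chloromethyl)oxane-2,4-diol, anomeric mixture | ClC[C@@H]1C[C@@H](O)CC(O)O1
A2 | alternative 1 | chloroacetaldehyde | ClCC=O
A3 | alternative 1 | acetaldehyde | CC=O
A4 | alternative 2 | 2,6-cis 2-[3,4-bis(benzyloxy)-5-methoxyphenyl]-6-{2-[3-methoxy-4-(pivaloyloxy)phenyl]ethyl}oxan-4-one | COc1cc(CC[C@H]2CC(=O)C[C@@H](c3cc(OCc4ccccc4)c(OCc4ccccc4)c(OC)c3)O2)ccc1OC(=O)C(C)(C)C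
A5 | alternative 2 | acyclic enol acetate: 4-{[3,4-bis(benzyloxy)-5-methoxyphenyl]methoxy}-6-[3-methoxy-4-(pivaloyloxy)phenyl]hex-1-en-2-yl acetate, ether carbon arranged as C5 of 22 | C=C(OC(C)=O)C[C@H](CCc1ccc(OC(=O)C(C)(C)C)c(OC)c1)OCc1cc(OCc2ccccc2)c(OCc2ccccc2)c(OC)c1
A6 | alternative 3 | (1S,5R) C1-silyloxy C5-hydroxy 3,3-dithiane of the diarylheptane chain | COc1cc(CC[C@@H](O)CC2(SCCCS2)C[C@@H](c2cc(OCc3ccccc3)c(OCc3ccccc3)c(OC)c2)O[Si](C)(C)C(C)(C)C)ccc1OCc1ccccc1
A7 | alternative 3 | tert-butyl(1,3-dithian-2-yl)dimethylsilane | CC(C)(C)[Si](C)(C)C1SCCCS1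
A8 | alternative 3 | (2R)-2-[3,4-bis(benzyloxy)-5-methoxyphenyl]oxirane | C1[C@@H](c2cc(OCc3ccccc3)c(OCc3ccccc3)c(OC)c2)O1
A9 | alternative 3 | (2R)-2-{2-[4-(benzyloxy)-3-methoxyphenyl]ethyl}oxirane | COc1cc(CC[C@@H]2CO2)ccc1OCc1ccccc1
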